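The synthesis rests on cutting the 5,6-dihydro-2H-pyran-2-one ring (O1, C2 carbonyl, C3, C4, C5, C6) across C5–C6 and O1–C2. The C3=C4 double bond lying opposite the O1–C6 bond is the retron of a hetero-Diels–Alder reaction. A chromium-catalysed asymmetric [4+2] cycloaddition between the aldehyde of a fully functionalised acetoxymethyl enal (from nerol) and a 1-silyloxy-2-alkyl diene (from ethyl crotonate) joins the two halves, closes the ring by forming C5–C6, places C3=C4 and sets the only stereocentre, C6. The precursors are an acyclic enal and an acyclic dienol ether; oxidation of the acetal carbon and desilylation finish the synthesis.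

Key step: step 9

Remark: ring atoms are cited in the pyran-2-one numbering (C2 = carbonyl carbon, C6 = stereocentre), whereas systematic names number the ring from the other side; the catalyst antipode in step 9 is the one expected to expose the Si face of the aldehyde, and the other antipode is equally available should the sense prove opposite.

Step 1
Reactants: 1 nerol [(2Z)-3,7-dimethylocta-2,6-dien-1-ol]
Product: 2 tert-butyl{[(2Z)-3,7-dimethylocta-2,6-dien-1-yl]oxy}diphenylsilane (neryl TBDPS ether)
Conditions: TBDPSCl, imidazole, CH2Cl2, 0 °C to rt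
Reagents that add atoms: tert-butyl(chloro)diphenylsilane (TBDPSCl), CC(C)(C)[Si](Cl)(c1ccccc1)c1ccccc1
Why: Silyl ether protection of the primary allylic alcohol gives a group that should survive the organolithium, acid and Lewis-acid steps and is removed by fluoride at the end.

Step 2
Reactants: 2 neryl TBDPS ether
Product: 3 rac-3-{(3Z)-5-[(tert-butyldiphenylsilyl)oxy]-3-methylpent-3-en-1-yl}-2,2-dimethyloxirane
Conditions: mCPBA (1.05 equiv), CH2Cl2, −20 to 0 °C
Reagents that add atoms: 3-chloroperoxybenzoic acid (mCPBA), OOC(=O)c1cccc(Cl)c1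
Why: Prilezhaev epoxidation should take the remote, more electron-rich 6,7-alkene in preference to the 2,3-alkene, which is deactivated by the allylic silyloxy group; the new stereocentre is racemic and is destroyed in step 3.

Step 3
Reactants: 3 epoxide
Product: 4 (4Z)-6-[(tert-butyldiphenylsilyl)oxy]-4-methylhex-4-enal
Conditions: H5IO6, THF/H2O, 0 °C
Reagents that add atoms: none
Why: Periodic acid opens the epoxide to the diol in situ (water entering at the tertiary carbon) and cleaves it in a Malaprade-type glycol cleavage, releasing acetone and the aldehyde without touching the (Z)-alkene.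

Step 4
Reactants: 4 aldehyde; 5 2-bromo-3,3-diethoxyprop-1-ene
Product: 8 rac-(6Z)-8-[(tert-butyldiphenylsilyl)oxy]-1,1-diethoxy-6-methyl-2-methylideneoct-6-en-3-yl acetate, via vinyllithium 6 (not isolated), via lithium alkoxide 7 (not isolated)
Conditions: 5, n-BuLi, THF, −78 °C; then 4; then Ac2O, −78 to 0 °C
Reagents that add atoms: acetic anhydride, CC(=O)OC(C)=O
Why: Bromine–lithium exchange gives an α-lithiated acrolein acetal (acrolein α-anion equivalent) that adds 1,2 to the aldehyde, and the lithium alkoxide is acetylated in the same flask; the carbinol centre is racemic and becomes sp2 in step 5.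

Step 5
Reactants: 8 acetoxy acetal
Product: 10 (2E,6Z)-8-[(tert-butyldiphenylsilyl)oxy]-2-formyl-6-methylocta-2,6-dien-1-yl acetate, via branched acetoxy enal 9 (not isolated)
Conditions: oxalic acid (cat.), THF/H2O, rt; then DABCO (20 mol %), THF, 50 °C
Reagents that add atoms: water, O
Why: Acid hydrolysis of the conjugated acetal unmasks the 2-substituted acrolein, and DABCO then relays the acetate from the secondary to the primary allylic position by reversible SN2'/SN2 addition–elimination (1,3-transposition of a Morita–Baylis–Hillman-type acetate), which under thermodynamic control should give the conjugated (E)-enal with the formyl group trans to the chain.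

Step 6
Reactants: 11 ethyl (2E)-but-2-enoate (ethyl crotonate); 12 5-bromo-2-methylpent-2-ene
Product: 14 rac-ethyl 2-(4-methylpent-3-en-1-yl)but-3-enoate, via lithium dienolate 13 (not isolated)
Conditions: LDA (LiN(i-Pr)2), THF/DMPU, −78 °C; then 12, −78 to 0 °C
Reagents that add atoms: none
Why: Kinetic γ-deprotonation gives the lithium dienolate, which the primary bromide alkylates at the α-carbon (deconjugative α-alkylation of an ester dienolate); the α-centre is racemic and becomes sp2 in step 7.

Step 7
Reactants: 14 β,γ-unsaturated ester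
Product: 16 (2E)-2-(4-methylpent-3-en-1-yl)but-2-enal, via deconjugated aldehyde 15 (not isolated)
Conditions: i-Bu2AlH (1.05 equiv), CH2Cl2, −78 °C; aqueous potassium sodium tartrate; then DBU (cat.), CH2Cl2, rt
Reagents that add atoms: none
Why: Partial reduction of the ester at low temperature should stop at the aldehyde because the tetrahedral aluminium hemiacetal persists until work-up, and catalytic DBU then moves the double bond into conjugation (base-catalysed isomerisation) to the more stable (E)-enal.

Step 8
Reactants: 16 (E)-enal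
Product: 17 tert-butyl(dimethyl){[(1E)-2-(4-methylpent-3-en-1-yl)buta-1,3-dien-1-yl]oxy}silane
Conditions: TBSOTf, Et3N, Et2O, 0 °C to rt
Reagents that add atoms: tert-butyldimethylsilyl trifluoromethanesulfonate (TBSOTf), CC(C)(C)[Si](C)(C)OS(=O)(=O)C(F)(F)F
Why: O-Silylation of the enal and γ-deprotonation by the amine through the favoured s-trans conformer (silyl dienol ether formation) should give the (1E)-1-silyloxydiene, the isomer that can reach the s-cis diene geometry.

Step 9
Reactants: 10 acetoxymethyl enal; 17 silyloxydiene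
Product: 19 (2E,6Z)-8-[(tert-butyldiphenylsilyl)oxy]-2-[(2S)-6-hydroxy-5-(4-methylpent-3-en-1-yl)-3,6-dihydro-2H-pyran-2-yl]-6-methylocta-2,6-dien-1-yl acetate (lactol as a mixture of hemiacetal epimers), via silyl acetal cycloadduct 18 (not isolated)
Conditions: CrCl(L) (5 mol %), 4 Å molecular sieves, tert-butyl methyl ether (minimal), rt; then AcOH/THF/H2O, 0 °C; L = C27H29NO2, the dianion of the Schiff base from 3-(1-adamantyl)-2-hydroxy-5-methylbenzaldehyde and (1S,2R)-1-aminoindan-2-ol
Reagents that add atoms: water, O
Why: The chromium centre binds the aldehyde of 10 as a Lewis acid and the electron-rich diene 17 adds across the C=O group in a concerted, asynchronous [4+2] cycloaddition, the known catalytic asymmetric hetero-Diels–Alder reaction of 1-oxygenated dienes with aldehydes, in which the unsubstituted diene terminus bonds to the carbonyl carbon (C5–C6) ahead of O1–C2. The six-membered dihydropyran ring is thus closed by cycloaddition, the two new ring bonds being C5–C6 and O1–C2, and C3=C4 appears in its final place. The new stereocentre C6 is set by the catalyst, whose adamantyl-flanked tridentate ligand should leave only the Si face of the bound aldehyde open and so give the (S) centre, whereas the acetal centre is of no consequence because step 10 turns it into the carbonyl carbon. Regioselectivity comes from the silyloxy group, which makes the far CH2 terminus of the diene its nucleophilic end, and the alkyl branch at C3 favours the s-cis conformer; any (1Z) isomer of 17 cannot reach that geometry and stays a spectator, so 17 is charged according to its (1E) content. The step needs chemoselectivity for the carbonyl group over the conjugated C=C bond of 10, which should follow because that alkene is trisubstituted and hindered and because the only electron-rich two-carbon unit of 17, its enol ether bond, is itself trisubstituted and a poor partner for an inverse-demand mode; the allylic acetate and both silyl ethers are inert to the mild Lewis acid. The labile allylic silyl acetal 18 is not purified but hydrolysed in the same flask by dilute acetic acid to lactol 19, which should leave the primary silyl ether, the acetate and C6 untouched.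

Step 10
Reactants: 19 lactol
Product: 20 (2E,6Z)-8-[(tert-butyldiphenylsilyl)oxy]-6-methyl-2-[(2S)-5-(4-methylpent-3-en-1-yl)-6-oxo-3,6-dihydro-2H-pyran-2-yl]octa-2,6-dien-1-yl acetate
Conditions: MnO2, CH2Cl2, rt
Reagents that add atoms: none
Why: MnO2 oxidises the allylic hemiacetal to the α,β-unsaturated δ-lactone (allylic oxidation of a lactol), which erases the hemiacetal stereocentre; the molecule carries no other free allylic alcohol, so the primary silyl ether, the acetate and C6 should remain untouched.

Step 11
Reactants: 20 silyl-protected lactone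
Product: 21 (2E,6Z)-8-hydroxy-6-methyl-2-[(2S)-5-(4-methylpent-3-en-1-yl)-6-oxo-3,6-dihydro-2H-pyran-2-yl]octa-2,6-dien-1-yl acetate (target)
Conditions: HF·pyridine, pyridine, THF, 0 °C to rt
Reagents that add atoms: none
Why: Fluoride-mediated desilylation under buffered, mildly acidic conditions cleaves the primary TBDPS ether, while the allylic acetate and the unsaturated lactone should be stable and C6 is not epimerisable under these conditions.

Compound list
1 | nerol, (2Z)-3,7-dimethylocta-2,6-dien-1-ol | CC(C)=CCC/C(C)=C\CO | starting material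
2 | tert-butyl{[(2Z)-3,7-dimethylocta-2,6-dien-1-yl]oxy}diphenylsilane | CC(C)=CCC/C(C)=C\CO[Si](c1ccccc1)(c1ccccc1)C(C)(C)C | intermediate
3 | rac-3-{(3Z)-5-[(tert-butyldiphenylsilyl)oxy]-3-methylpent-3-en-1-yl}-2,2-dimethyloxirane | CC1(C)OC1CC/C(C)=C\CO[Si](c2ccccc2)(c2ccccc2)C(C)(C)C | intermediate
4 | (4Z)-6-[(tert-butyldiphenylsilyl)oxy]-4-methylhex-4-enal | O=CCC/C(C)=C\CO[Si](c1ccccc1)(c1ccccc1)C(C)(C)C | intermediate
5 | 2-bromo-3,3-diethoxyprop-1-ene | C=C(Br)C(OCC)OCC | starting material
6 | (3,3-diethoxyprop-1-en-2-yl)lithium (not isolated) | [Li]C(=C)C(OCC)OCC | intermediate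
7 | lithium rac-(6Z)-8-[(tert-butyldiphenylsilyl)oxy]-1,1-diethoxy-6-methyl-2-methylideneoct-6-en-3-olate (not isolated) | [Li]OC(CC/C(C)=C\CO[Si](c1ccccc1)(c1ccccc1)C(C)(C)C)C(=C)C(OCC)OCC | intermediate
8 | rac-(6Z)-8-[(tert-butyldiphenylsilyl)oxy]-1,1-diethoxy-6-methyl-2-methylideneoct-6-en-3-yl acetate | CCOC(OCC)C(=C)C(OC(C)=O)CC/C(C)=C\CO[Si](c1ccccc1)(c1ccccc1)C(C)(C)C | intermediate
9 | rac-(6Z)-8-[(tert-butyldiphenylsilyl)oxy]-2-formyl-6-methylocta-1,6-dien-3-yl acetate (not isolated) | O=CC(=C)C(OC(C)=O)CC/C(C)=C\CO[Si](c1ccccc1)(c1ccccc1)C(C)(C)C | intermediate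
10 | (2E,6Z)-8-[(tert-butyldiphenylsilyl)oxy]-2-formyl-6-methylocta-2,6-dien-1-yl acetate | CC(=O)OC/C(C=O)=C\CC/C(C)=C\CO[Si](c1ccccc1)(c1ccccc1)C(C)(C)C | intermediate
11 | ethyl (2E)-but-2-enoate (ethyl crotonate) | C/C=C/C(=O)OCC | starting material
12 | 5-bromo-2-methylpent-2-ene | CC(C)=CCCBr | starting material
13 | lithium 1-ethoxybuta-1,3-dien-1-olate (not isolated) | C=CC=C(OCC)O[Li] | intermediate
14 | rac-ethyl 2-(4-methylpent-3-en-1-yl)but-3-enoate | CCOC(=O)C(C=C)CCC=C(C)C | intermediate
15 | rac-2-(4-methylpent-3-en-1-yl)but-3-enal (not isolated) | O=CC(C=C)CCC=C(C)C | intermediate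
16 | (2E)-2-(4-methylpent-3-en-1-yl)but-2-enal | C/C=C(/C=O)CCC=C(C)C | intermediate
17 | tert-butyl(dimethyl){[(1E)-2-(4-methylpent-3-en-1-yl)buta-1,3-dien-1-yl]oxy}silane | CC(C)(C)[Si](C)(C)O/C=C(/C=C)CCC=C(C)C | intermediate
18 | (2E,6Z)-2-{(2S)-6-[(tert-butyldimethylsilyl)oxy]-5-(4-methylpent-3-en-1-yl)-3,6-dihydro-2H-pyran-2-yl}-8-[(tert-butyldiphenylsilyl)oxy]-6-methylocta-2,6-dien-1-yl acetate (epimers at the acetal carbon; not isolated) | CC(=O)OC/C(=C\CC/C(C)=C\CO[Si](c2ccccc2)(c2ccccc2)C(C)(C)C)[C@@H]1CC=C(CCC=C(C)C)C(O[Si](C)(C)C(C)(C)C)O1 | intermediate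
19 | (2E,6Z)-8-[(tert-butyldiphenylsilyl)oxy]-2-[(2S)-6-hydroxy-5-(4-methylpent-3-en-1-yl)-3,6-dihydro-2H-pyran-2-yl]-6-methylocta-2,6-dien-1-yl acetate (epimers at the hemiacetal carbon) | CC(=O)OC/C(=C\CC/C(C)=C\CO[Si](c2ccccc2)(c2ccccc2)C(C)(C)C)[C@@H]1CC=C(CCC=C(C)C)C(O)O1 | intermediate
20 | (2E,6Z)-8-[(tert-butyldiphenylsilyl)oxy]-6-methyl-2-[(2S)-5-(4-methylpent-3-en-1-yl)-6-oxo-3,6-dihydro-2H-pyran-2-yl]octa-2,6-dien-1-yl acetate | CC(=O)OC/C(=C\CC/C(C)=C\CO[Si](c2ccccc2)(c2ccccc2)C(C)(C)C)[C@@H]1CC=C(CCC=C(C)C)C(=O)O1 | intermediate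
21 | (2E,6Z)-8-hydroxy-6-methyl-2-[(2S)-5-(4-methylpent-3-en-1-yl)-6-oxo-3,6-dihydro-2H-pyran-2-yl]octa-2,6-dien-1-yl acetate | CC(=O)OC/C(=C\CC/C(C)=C\CO)[C@@H]1CC=C(CCC=C(C)C)C(=O)O1 | target

Total step count: 11. Longest linear sequence: 8 steps (steps 1–5, then 9–11).

Steps most likely to fail

1. Step 9. The enal may be consumed through competing cycloaddition modes (its C=C–C=O unit acting as a heterodiene, or its C=C bond as a dienophile), and turnover or facial selectivity may be poor with a conjugated, α-branched aldehyde. During the acidic hydrolysis the lactol may also open to the hydroxy enal and lose its (Z) geometry. The fallback sets out from aldehyde 10 and ester 14 and replaces the cycloaddition by a direct catalytic asymmetric vinylogous aldol–lactonisation: Cu(MeCN)4PF6 and (R)- or (S)-DTBM-SEGPHOS (5 mol % each), 2-tert-butyl-1,1,3,3-tetramethylguanidine (10 mol %), THF, 0 °C. Soft enolisation of 14 should give a metal-bound dienolate that attacks the aldehyde carbon through its γ-carbon with 1,2-selectivity, and the resulting (Z)-configured alkoxide lactonises with loss of ethoxide. This returns to the route at lactone 20 and bypasses steps 7 to 10 (no new compound, F0).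

2. Step 5. The 1,3-transposition of the acetate may stop short or give an E/Z mixture, and the unmasked 2-substituted acrolein may oligomerise. The fallback sets out from aldehyde 4 and fixes the alkene geometry at the ester oxidation level. A Morita–Baylis–Hillman reaction with methyl acrylate (DABCO, rt) gives rac-methyl (6Z)-8-[(tert-butyldiphenylsilyl)oxy]-3-hydroxy-6-methyl-2-methylideneoct-6-enoate F1. NBS/Me2S (CH2Cl2, 0 °C) converts it with allylic transposition into methyl (2Z,6Z)-2-(bromomethyl)-8-[(tert-butyldiphenylsilyl)oxy]-6-methylocta-2,6-dienoate F2, in which the ester is trans to the chain. Reduction with i-Bu2AlH (CH2Cl2, −78 °C) gives (2Z,6Z)-2-(bromomethyl)-8-[(tert-butyldiphenylsilyl)oxy]-6-methylocta-2,6-dien-1-ol F3. Displacement of the bromide with KOAc (DMF, rt) gives (2Z,6Z)-8-[(tert-butyldiphenylsilyl)oxy]-2-(hydroxymethyl)-6-methylocta-2,6-dien-1-yl acetate F4. This is oxidised without delay with MnO2 (CH2Cl2), to forestall acetyl migration, and the route is rejoined at enal 10.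

3. Step 7. The reduction may run on to the primary alcohol, and material may be lost by self-condensation of the aldehyde during the base-mediated conjugation. The fallback sets out from bromide 12 and reaches the aldehyde oxidation level without any reduction. (2E)-N-cyclohexylbut-2-en-1-imine F5 (from crotonaldehyde and cyclohexylamine) is deprotonated with LDA (LiN(i-Pr)2, THF, −78 °C) and alkylated at its α-carbon with 12 to give rac-N-cyclohexyl-2-(4-methylpent-3-en-1-yl)but-3-en-1-imine F6. Hydrolysis with aqueous oxalic acid followed by a catalytic amount of DBU returns the route at enal 16, replacing steps 6 and 7.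

Further compounds
F0 | step 9 | none | none
F1 | step 5 | rac-methyl (6Z)-8-[(tert-butyldiphenylsilyl)oxy]-3-hydroxy-6-methyl-2-methylideneoct-6-enoate | C=C(C(=O)OC)C(O)CC/C(C)=C\CO[Si](c1ccccc1)(c1ccccc1)C(C)(C)C
F2 | step 5 | methyl (2Z,6Z)-2-(bromomethyl)-8-[(tert-butyldiphenylsilyl)oxy]-6-methylocta-2,6-dienoate | COC(=O)/C(CBr)=C/CC/C(C)=C\CO[Si](c1ccccc1)(c1ccccc1)C(C)(C)C
F3 | step 5 | (2Z,6Z)-2-(bromomethyl)-8-[(tert-butyldiphenylsilyl)oxy]-6-methylocta-2,6-dien-1-ol | OC/C(CBr)=C/CC/C(C)=C\CO[Si](c1ccccc1)(c1ccccc1)C(C)(C)C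
F4 | step 5 | (2Z,6Z)-8-[(tert-butyldiphenylsilyl)oxy]-2-(hydroxymethyl)-6-methylocta-2,6-dien-1-yl acetate | CC(=O)OC/C(CO)=C\CC/C(C)=C\CO[Si](c1ccccc1)(c1ccccc1)C(C)(C)C
F5 | step 7 | (2E)-N-cyclohexylbut-2-en-1-imine | C/C=C/C=NC1CCCCC1
F6 | step 7 | rac-N-cyclohexyl-2-(4-methylpent-3-en-1-yl)but-3-en-1-imine | C=CC(CCC=C(C)C)C=NC1CCCCC1
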